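**Plan**

- Retrosynthesis: target 18 ← acetal 17 (unmask the C4 aldehyde) ← chloride 16 (C7–Cl to C7–CH3) ← cut of both bonds that tie the C1(=O)–C2=C3 unit to the benzo ring (C1–C7a and C3–C3a), giving cyclopropenone 6 and aryne 14 (from silyl triflate 12).
- Feature used: C1, C2 and C3 of the five-membered ring are joined to the benzene ring only at the adjacent carbons C7a and C3a. They therefore map onto a cyclopropenone (strained C1–C3 bond) and onto the two carbons of an aryne; C3 is beta to the C1 carbonyl, so a phosphine can leave from it.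
- Forward order: guaiazulene → 3-iodide → 3-propynyl → cyclopropenone 6 (three-membered ring); 2-bromo-3-chlorophenol → formylation → acetal → silyl triflate 12; a phosphine-catalysed (3+2) annulation then closes the indenone five-membered ring with all substituents in place.
- Helpers: chlorine at C7 steers the aryne addition and is then exchanged for methyl; the dioxolane masks the C4 aldehyde and is hydrolysed last.
- Stereochemistry: the target has no stereocentre and no stereogenic double bond; only regiochemistry has to be set (chlorine-induced aryne distortion, less hindered cyclopropenone carbon).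

Key step: step 7

Assumption: guaiazulene, propyne (as a THF solution) and 2-bromo-3-chlorophenol are taken as purchasable; "guaiazulen-3-yl" means 5-isopropyl-3,8-dimethylazulen-1-yl.

**Route**

Step 1
Reactants: 1 guaiazulene (7-isopropyl-1,4-dimethylazulene)
Product: 2 3-iodoguaiazulene (1-iodo-5-isopropyl-3,8-dimethylazulene), used at once
Conditions: NIS (1.0 equiv), CH2Cl2, 0 °C, dark
Reagents that add atoms: N-iodosuccinimide, O=C1CCC(=O)N1I
Why: Electrophilic aromatic iodination should occur at C3, the only free and most nucleophilic position of the five-membered ring of the azulene.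

Step 2
Reactants: 2 3-iodoguaiazulene; 3 propyne
Product: 4 3-(prop-1-yn-1-yl)guaiazulene
Conditions: propyne (THF solution, excess), PdCl2(PPh3)2 (3 mol %), CuI (5 mol %), Et3N, THF, rt
Reagents that add atoms: none
Why: Sonogashira coupling of an electron-rich aryl iodide with a terminal alkyne runs at room temperature, which suits the labile iodide, and nothing else in the molecule reacts.

Step 3
Reactants: 4 3-(prop-1-yn-1-yl)guaiazulene
Product: 6 2-(guaiazulen-3-yl)-3-methylcycloprop-2-en-1-one, via gem-difluorocyclopropene 5 (not isolated)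
Conditions: TMSCF3, NaI, THF, 65 °C (sealed tube); then wet silica gel, rt
Reagents that add atoms: (trifluoromethyl)trimethylsilane, C[Si](C)(C)C(F)(F)F; water, O
Why: Difluorocarbene from TMSCF3/NaI should add (2+1) to the electron-rich alkyne, and the gem-difluorocyclopropene, which ionises easily beside the donor azulenyl group, is hydrolysed to the cyclopropenone (the standard difluorocarbene route to cyclopropenones).

Step 4
Reactants: 7 2-bromo-3-chlorophenol
Product: 8 3-bromo-4-chloro-2-hydroxybenzaldehyde
Conditions: MgCl2, Et3N, paraformaldehyde, THF, reflux; dilute HCl work-up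
Reagents that add atoms: paraformaldehyde (formaldehyde), C=O
Why: The magnesium phenoxide-directed ortho-formylation (Casnati–Skattebøl reaction) is ortho-specific, and only C6 is a free ortho position, so the formyl group should enter next to the hydroxyl group.

Step 5
Reactants: 8 3-bromo-4-chloro-2-hydroxybenzaldehyde
Product: 9 2-bromo-3-chloro-6-(1,3-dioxolan-2-yl)phenol
Conditions: ethylene glycol, TsOH·H2O (cat.), toluene, reflux, Dean–Stark trap
Reagents that add atoms: ethylene glycol, OCCO
Why: Acid-catalysed acetalisation with azeotropic removal of water masks the aldehyde, which would otherwise be attacked by n-BuLi in step 6 and by the ylide in step 7.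

Step 6
Reactants: 9 2-bromo-3-chloro-6-(1,3-dioxolan-2-yl)phenol
Product: 12 3-chloro-6-(1,3-dioxolan-2-yl)-2-(trimethylsilyl)phenyl trifluoromethanesulfonate, via aryl trimethylsilyl ether 10 (not isolated), via lithium 2-silylphenoxide 11 (not isolated)
Conditions: HMDS, THF, reflux, then evaporation; n-BuLi, THF, −78 °C; Tf2O, −78 °C to rt
Reagents that add atoms: hexamethyldisilazane, C[Si](C)(C)N[Si](C)(C)C; trifluoromethanesulfonic anhydride, O=S(=O)(OS(=O)(=O)C(F)(F)F)C(F)(F)F
Why: O-Silylation, bromine–lithium exchange with O-to-C 1,3-silyl shift (retro-Brook rearrangement) and triflation of the phenoxide form the standard one-pot route to 2-silylaryl triflates; the acetal and the C–Cl bond should survive at −78 °C.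

Step 7
Reactants: 6 2-(guaiazulen-3-yl)-3-methylcycloprop-2-en-1-one; 12 3-chloro-6-(1,3-dioxolan-2-yl)-2-(trimethylsilyl)phenyl trifluoromethanesulfonate
Product: 16 7-chloro-4-(1,3-dioxolan-2-yl)-2-(guaiazulen-3-yl)-3-methyl-1H-inden-1-one, via ketenyl phosphorus ylide 13 (not isolated), via 3-chloro-6-(1,3-dioxolan-2-yl)benzyne 14 (not isolated), via 3-phosphonioindenolate 15 (not isolated)
Conditions: 12 (1.5 equiv), PPh3 (20 mol %), CsF (3 equiv), MeCN–toluene 1:1, 4 Å molecular sieves, rt to 40 °C
Reagents that add atoms: none
Why: Proposed new method: PPh3 should add to the methyl-bearing ring carbon of 6 and open the strained C1–C3 bond to the ketenyl phosphorus ylide 13, whose ylide carbon (the future C3) attacks aryne 14 released slowly from 12 by fluoride; the aryl anion so formed at the future C7a adds to the ketene carbon to give enolate 15, and E1cB loss of PPh3 from C3 delivers the enone of 16 and returns the catalyst. The closest known reaction type is the phosphine-catalysed (3+2) annulation of cyclopropenones with aldehydes, ketones or imines, which runs through the same ylide, ring closure onto the ketene and phosphine loss; new here is the aryne as two-atom partner, a species otherwise well known to take up carbon nucleophiles and pass the aryl anion to a neighbouring electrophile. The five-membered ring is closed in the second bond-forming event, a 5-exo-dig attack of the aryl anion on the sp carbon of the ketene, after an intermolecular first C–C bond. No stereocentre is set, since C3 is tetrahedral only in 15. Two regioselectivities are needed: the phosphine must attack the methyl-bearing and not the azulenyl-bearing carbon, which the bulk of the guaiazulenyl group (its peri methyl group) and its donor conjugation to that carbon should secure, and the ylide carbon must bond to the aryne carbon beside the acetal-bearing carbon, which the chlorine should secure because it distorts the aryne so that nucleophiles attack the carbon remote from it and the negative charge arises next to C–Cl. The step also needs chemoselectivity for the ylide over free PPh3 and over the cyclopropenone oxygen as partners of the aryne, for which 6 is kept in excess over the steady-state aryne and the acetal keeps the aldehyde, itself a partner for 13, out of play.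

Step 8
Reactants: 16 7-chloro-4-(1,3-dioxolan-2-yl)-2-(guaiazulen-3-yl)-3-methyl-1H-inden-1-one
Product: 17 4-(1,3-dioxolan-2-yl)-2-(guaiazulen-3-yl)-3,7-dimethyl-1H-inden-1-one
Conditions: MeB(OH)2 (3 equiv), Pd(OAc)2 (5 mol %), SPhos (10 mol %), K3PO4, toluene–H2O 10:1, 90 °C
Reagents that add atoms: methylboronic acid, CB(O)O
Why: Suzuki–Miyaura methylation of an aryl chloride activated by the ortho ketone replaces the regiocontrol helper by the C7 methyl group, and the acetal, enone and azulene should tolerate the mild base.

Step 9
Reactants: 17 4-(1,3-dioxolan-2-yl)-2-(guaiazulen-3-yl)-3,7-dimethyl-1H-inden-1-one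
Product: 18 2-(5-isopropyl-3,8-dimethylazulen-1-yl)-3,7-dimethyl-1-oxo-1H-indene-4-carbaldehyde (target)
Conditions: aqueous HCl (1 M), THF, rt
Reagents that add atoms: water, O
Why: Mild acid-catalysed acetal hydrolysis releases the C4 aldehyde, and dilute acid at room temperature should neither protonate the azulene irreversibly nor touch the indenone.

**Compound list**

1 | guaiazulene (7-isopropyl-1,4-dimethylazulene) | c1cc(C)c2cc(C(C)C)ccc(C)c1-2 | starting material
2 | 3-iodoguaiazulene (1-iodo-5-isopropyl-3,8-dimethylazulene) | Ic1cc(C)c2cc(C(C)C)ccc(C)c1-2 | intermediate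
3 | propyne | CC#C | starting material
4 | 3-(prop-1-yn-1-yl)guaiazulene | CC#Cc1cc(C)c2cc(C(C)C)ccc(C)c1-2 | intermediate
5 | 3,3-difluoro-1-(guaiazulen-3-yl)-2-methylcyclopropene | CC1=C(c2cc(C)c3cc(C(C)C)ccc(C)c2-3)C1(F)F | intermediate
6 | 2-(guaiazulen-3-yl)-3-methylcycloprop-2-en-1-one | CC1=C(c2cc(C)c3cc(C(C)C)ccc(C)c2-3)C1=O | intermediate
7 | 2-bromo-3-chlorophenol | Oc1cccc(Cl)c1Br | starting material
8 | 3-bromo-4-chloro-2-hydroxybenzaldehyde | O=Cc1ccc(Cl)c(Br)c1O | intermediate
9 | 2-bromo-3-chloro-6-(1,3-dioxolan-2-yl)phenol | Oc1c(C2OCCO2)ccc(Cl)c1Br | intermediate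
10 | [2-bromo-3-chloro-6-(1,3-dioxolan-2-yl)phenoxy]trimethylsilane | C[Si](C)(C)Oc1c(C2OCCO2)ccc(Cl)c1Br | intermediate
11 | lithium 3-chloro-6-(1,3-dioxolan-2-yl)-2-(trimethylsilyl)phenoxide | [Li]Oc1c(C2OCCO2)ccc(Cl)c1[Si](C)(C)C | intermediate
12 | 3-chloro-6-(1,3-dioxolan-2-yl)-2-(trimethylsilyl)phenyl trifluoromethanesulfonate | FC(F)(F)S(=O)(=O)Oc1c(C2OCCO2)ccc(Cl)c1[Si](C)(C)C | intermediate
13 | 2-(guaiazulen-3-yl)-3-(triphenyl-λ5-phosphanylidene)but-1-en-1-one (ketenyl phosphorus ylide) | CC(=P(c1ccccc1)(c1ccccc1)c1ccccc1)C(=C=O)c1cc(C)c2cc(C(C)C)ccc(C)c1-2 | intermediate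
14 | 3-chloro-6-(1,3-dioxolan-2-yl)benzyne | ClC1=CC=C(C2OCCO2)C#C1 | intermediate
15 | 7-chloro-4-(1,3-dioxolan-2-yl)-2-(guaiazulen-3-yl)-3-methyl-3-(triphenylphosphonio)-3H-inden-1-olate | CC1([P+](c2ccccc2)(c2ccccc2)c2ccccc2)C(c2cc(C)c3cc(C(C)C)ccc(C)c2-3)=C([O-])c2c(Cl)ccc(C3OCCO3)c21 | intermediate
16 | 7-chloro-4-(1,3-dioxolan-2-yl)-2-(guaiazulen-3-yl)-3-methyl-1H-inden-1-one | CC1=C(c2cc(C)c3cc(C(C)C)ccc(C)c2-3)C(=O)c2c(Cl)ccc(C3OCCO3)c21 | intermediate
17 | 4-(1,3-dioxolan-2-yl)-2-(guaiazulen-3-yl)-3,7-dimethyl-1H-inden-1-one | CC1=C(c2cc(C)c3cc(C(C)C)ccc(C)c2-3)C(=O)c2c(C)ccc(C3OCCO3)c21 | intermediate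
18 | 2-(5-isopropyl-3,8-dimethylazulen-1-yl)-3,7-dimethyl-1-oxo-1H-indene-4-carbaldehyde | CC1=C(c2cc(C)c3cc(C(C)C)ccc(C)c2-3)C(=O)c2c(C)ccc(C=O)c21 | target

**Summary**

Total step count: 9. Longest linear sequence: 6 steps (steps 1, 2, 3, 7, 8, 9, or steps 4, 5, 6, 7, 8, 9).

**Steps most likely to fail**

1. Step 7. The phosphine may add to the wrong cyclopropenone carbon, or the ylide to the wrong aryne carbon (loss of regiocontrol, also through steric repulsion by the acetal). The aryne may also be intercepted by free phosphine or by the cyclopropenone oxygen before the ylide reacts. Fallback by known chemistry, setting out from phenol 9 and alkyne 4 and coming back at 16: phenol 9 is deprotonated with NaH and subjected to bromine–lithium exchange (t-BuLi, THF, −78 °C) and formylation with DMF. This should give 6-chloro-3-(1,3-dioxolan-2-yl)-2-hydroxybenzaldehyde F1. Triflation (Tf2O, pyridine, CH2Cl2, 0 °C) gives 3-chloro-6-(1,3-dioxolan-2-yl)-2-formylphenyl trifluoromethanesulfonate F2. A Larock indenone annulation of F2 with alkyne 4 (Pd(OAc)2, NaOAc, n-Bu4NCl, DMF, 100 °C) should then give 16. The aryl group adds to the methyl-bearing alkyne carbon and the vinylpalladium carbon bearing the bulkier azulenyl group adds to the aldehyde.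

2. Step 3. Difluorocarbene may cyclopropanate the electron-rich π bonds of the azulene in competition with the alkyne, and material may decompose during the hydrolysis. Fallback, setting out from iodide 2 and coming back at 6: the known cyclopropenone neopentyl glycol acetal (6,6-dimethyl-4,8-dioxaspiro[2.5]oct-1-ene) is lithiated (n-BuLi, THF/HMPA, −78 °C) and methylated with MeI to give 1,6,6-trimethyl-4,8-dioxaspiro[2.5]oct-1-ene F3. A second lithiation, transmetalation with ZnCl2 and Negishi coupling with 2 (Pd(PPh3)4, THF, rt) give 1-(guaiazulen-3-yl)-2,6,6-trimethyl-4,8-dioxaspiro[2.5]oct-1-ene F4. Hydrolysis of the acetal (Amberlyst 15, wet THF, rt) should give 6 without any carbene meeting the azulene.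

3. Step 2. The light- and acid-sensitive iodide 2 may deiodinate or dimerise oxidatively before or during the coupling. Fallback, setting out from guaiazulene 1 and coming back at 4: Vilsmeier–Haack formylation (POCl3, DMF, 0 °C to rt, aqueous NaOH work-up) gives the stable guaiazulene-3-carbaldehyde F5. Dibromo-olefination (CBr4, PPh3, CH2Cl2, 0 °C) gives 3-(2,2-dibromovinyl)guaiazulene F6. Treatment with n-BuLi (2 equiv, THF, −78 °C) and then MeI (Corey–Fuchs sequence with methylation of the lithium acetylide) should give 4 without a haloazulene.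

**Further compounds**

F1 | step 7 | 6-chloro-3-(1,3-dioxolan-2-yl)-2-hydroxybenzaldehyde | O=Cc1c(Cl)ccc(C2OCCO2)c1O
F2 | step 7 | 3-chloro-6-(1,3-dioxolan-2-yl)-2-formylphenyl trifluoromethanesulfonate | O=Cc1c(Cl)ccc(C2OCCO2)c1OS(=O)(=O)C(F)(F)F
F3 | step 3 | 1,6,6-trimethyl-4,8-dioxaspiro[2.5]oct-1-ene | CC1=CC12OCC(C)(C)CO2
F4 | step 3 | 1-(guaiazulen-3-yl)-2,6,6-trimethyl-4,8-dioxaspiro[2.5]oct-1-ene | CC1=C(c2cc(C)c3cc(C(C)C)ccc(C)c2-3)C14OCC(C)(C)CO4
F5 | step 2 | guaiazulene-3-carbaldehyde (5-isopropyl-3,8-dimethylazulene-1-carbaldehyde) | O=Cc1cc(C)c2cc(C(C)C)ccc(C)c1-2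
F6 | step 2 | 3-(2,2-dibromovinyl)guaiazulene | BrC(Br)=Cc1cc(C)c2cc(C(C)C)ccc(C)c1-2
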